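## Retrosynthetic overview

1. Target 25 ← 24 by removal of two MOM groups; 24 is cut in the side chain between the benzylic CH2 on C2' of ring B and the vinylic CH, giving flavanone salicyl alcohol 12 and the (E)-C9 alkenylboronic acid 20.
2. Enabling feature: on ring B the 3'-OH is ortho to C2', the carbon that carries the side-chain CH2. O3'–C3'–C2'–CH2 is therefore a latent o-quinone methide, and O3' can hold boron so that the alkenyl group reaches CH2 through a six-membered B–O3'–C3'–C2'–CH2–C transition state.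
3. 12 ← 11 ← arylboronic acid 8 + chromone 10 by Rh-catalysed asymmetric 1,4-addition, which sets C2.
4. 8 ← 2,3-dihydroxybenzaldehyde (its CHO carbon becomes the benzylic CH2); 20 ← 6-methylhept-5-en-2-one via the alkyne and Zr-catalysed methylalumination, which sets the E alkene.
5. Rings: A and C come intact from 7-hydroxychromone and ring B from the starting arene. No ring of the target is built; the only ring formed is the temporary 1,3,2-dioxaborin of the key step, which opens again in the same flask.

Key step: step 12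

Remark (assumption): in step 7 the (S)-bisphosphine is assumed to give the 2S flavanone, by analogy with the cyclohexenone model of Rh-catalysed 1,4-additions. If the sense is the opposite, the (R)-ligand is used.

## Route

Step 1
Reactants: 1 2,3-dihydroxybenzaldehyde
Product: 2 2-hydroxy-3-(methoxymethoxy)benzaldehyde
Conditions: NaH (2.2 equiv), THF/DMF, 0 °C; MOMCl (1.0 equiv), 0 → 23 °C
Reagents that add atoms: chloromethyl methyl ether (MOMCl), COCCl
Why: Williamson-type O-alkylation of the dianion, in which the 2-phenoxide is stabilised by conjugation with and chelation to the ortho formyl group, so the 3-phenoxide should be the more nucleophilic site and be alkylated selectively.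

Step 2
Reactants: 2 2-hydroxy-3-(methoxymethoxy)benzaldehyde
Product: 3 2-(hydroxymethyl)-6-(methoxymethoxy)phenol
Conditions: NaBH4, MeOH/THF, 0 °C
Reagents that add atoms: none
Why: Borohydride reduction of the aldehyde to the salicyl alcohol, with the aryl MOM ether inert.

Step 3
Reactants: 3 2-(hydroxymethyl)-6-(methoxymethoxy)phenol
Product: 4 2-(benzyloxy)-1-[(benzyloxy)methyl]-3-(methoxymethoxy)benzene
Conditions: NaH (2.4 equiv), BnBr (2.2 equiv), Bu4NI (cat.), DMF, 0 → 40 °C
Reagents that add atoms: benzyl bromide, BrCc1ccccc1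
Why: Double Williamson etherification of the phenoxide and the primary alkoxide.

Step 4
Reactants: 4 2-(benzyloxy)-1-[(benzyloxy)methyl]-3-(methoxymethoxy)benzene
Product: 5 1-bromo-3-(benzyloxy)-2-[(benzyloxy)methyl]-4-(methoxymethoxy)benzene
Conditions: NBS (1.05 equiv), MeCN, 0 → 23 °C, dark
Reagents that add atoms: N-bromosuccinimide, O=C1CCC(=O)N1Br
Why: Electrophilic aromatic bromination, directed para by the OMOM group (one free ortho neighbour, coplanar), whereas the doubly flanked benzyloxy group is twisted out of conjugation; this para position is the ring carbon next to the CH2OBn group.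

Step 5
Reactants: 5 1-bromo-3-(benzyloxy)-2-[(benzyloxy)methyl]-4-(methoxymethoxy)benzene
Product: 8 {3-(benzyloxy)-2-[(benzyloxy)methyl]-4-(methoxymethoxy)phenyl}boronic acid, via aryllithium 6 (not isolated), via lithium aryltriisopropoxyborate 7 (not isolated)
Conditions: B(OiPr)3 (1.5 equiv), then n-BuLi (1.1 equiv), THF/PhMe, −78 °C (in situ quench); aq. NH4Cl, 23 °C
Reagents that add atoms: triisopropyl borate, CC(C)OB(OC(C)C)OC(C)C; water, O
Why: Bromine–lithium exchange with immediate borate trapping, which should suppress Wittig rearrangement of the neighbouring benzyl ether, followed by hydrolysis of the borate to the boronic acid at a pH the MOM ether tolerates.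

Step 6
Reactants: 9 7-hydroxy-4H-chromen-4-one
Product: 10 7-(methoxymethoxy)-4H-chromen-4-one
Conditions: MOMCl (1.3 equiv), i-Pr2NEt, CH2Cl2, 0 → 23 °C
Reagents that add atoms: chloromethyl methyl ether (MOMCl), COCCl
Why: O-alkylation of the acidic 7-phenol, which removes the phenoxide that would deactivate the chromone as an acceptor.

Step 7
Reactants: 8 {3-(benzyloxy)-2-[(benzyloxy)methyl]-4-(methoxymethoxy)phenyl}boronic acid; 10 7-(methoxymethoxy)-4H-chromen-4-one
Product: 11 (2S)-2-{3-(benzyloxy)-2-[(benzyloxy)methyl]-4-(methoxymethoxy)phenyl}-7-(methoxymethoxy)chroman-4-one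
Conditions: [Rh(OH)(cod)]2 (2.5 mol %), (S)-MeO-F12-BIPHEP (5.5 mol %), 8 (2.5 equiv), PhMe/H2O 10:1, 40 °C
Reagents that add atoms: none
Why: Rh(I)-catalysed asymmetric 1,4-addition of an arylboronic acid to a chromone (Hayashi–Miyaura type), in which the aryl–Rh species inserts the C2=C3 bond on the face selected by the C2-symmetric bisphosphine and so sets the 2S centre, while the base-free aqueous medium should prevent retro-oxa-Michael opening.

Step 8
Reactants: 11 (2S)-2-{3-(benzyloxy)-2-[(benzyloxy)methyl]-4-(methoxymethoxy)phenyl}-7-(methoxymethoxy)chroman-4-one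
Product: 12 (2S)-2-[3-hydroxy-2-(hydroxymethyl)-4-(methoxymethoxy)phenyl]-7-(methoxymethoxy)chroman-4-one
Conditions: H2 (1 atm), 10 % Pd/C, EtOAc, 23 °C, stopped at 2 equiv uptake
Reagents that add atoms: none
Why: Hydrogenolysis of the aryl benzyl ether and of the unhindered PhCH2–O bond of the dibenzylic ether, which should be faster than cleavage of the hindered, electron-rich ArCH2–OH bond or of the C2–O1 bond, in a neutral medium that leaves the MOM groups and C2 untouched.

Step 9
Reactants: 13 6-methylhept-5-en-2-one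
Product: 15 6-methylhept-5-en-1-yne, via enol phosphate 14 (not isolated)
Conditions: LDA (1.05 equiv), THF, −78 °C; ClP(O)(OEt)2, −78 → 23 °C; then LDA (2.3 equiv), THF, −78 → 23 °C; aq. NH4Cl
Reagents that add atoms: none
Why: Negishi conversion of a methyl ketone into a terminal alkyne by phosphorylation of the kinetic (terminal) enolate and base-induced elimination of diethyl phosphate.

Step 10
Reactants: 15 6-methylhept-5-en-1-yne
Product: 17 (1E)-1-iodo-2,6-dimethylhepta-1,5-diene, via alkenylalane 16 (not isolated)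
Conditions: Me3Al (2.0 equiv), Cp2ZrCl2 (0.25 equiv), CH2Cl2, 23 °C; then I2 (1.2 equiv), THF, −30 → 0 °C
Reagents that add atoms: trimethylaluminium, C[Al](C)C; iodine, II
Why: Negishi Zr-catalysed carboalumination adds methyl and aluminium syn across the alkyne with aluminium on the terminal carbon, and iodinolysis with retention should give the E trisubstituted alkenyl iodide.

Step 11
Reactants: 17 (1E)-1-iodo-2,6-dimethylhepta-1,5-diene
Product: 20 [(1E)-2,6-dimethylhepta-1,5-dien-1-yl]boronic acid, via alkenyllithium 18 (not isolated), via lithium alkenyltriisopropoxyborate 19 (not isolated)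
Conditions: t-BuLi (2.1 equiv), Et2O, −78 °C; B(OiPr)3 (1.5 equiv), −78 → 0 °C; 1 M HCl, 0 °C (brief)
Reagents that add atoms: triisopropyl borate, CC(C)OB(OC(C)C)OC(C)C; water, O
Why: Iodine–lithium exchange and borylation both proceed with retention at the sp2 carbon, and hydrolysis of the borate gives the boronic acid.

Step 12
Reactants: 12 (2S)-2-[3-hydroxy-2-(hydroxymethyl)-4-(methoxymethoxy)phenyl]-7-(methoxymethoxy)chroman-4-one; 20 [(1E)-2,6-dimethylhepta-1,5-dien-1-yl]boronic acid
Product: 24 (2S)-2-{2-[(2E)-3,7-dimethylocta-2,6-dien-1-yl]-3-hydroxy-4-(methoxymethoxy)phenyl}-7-(methoxymethoxy)chroman-4-one, via cyclic alkenylboronate 21 (not isolated), via o-quinone methide borate 22 (not isolated), via aryl borate 23 (not isolated)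
Conditions: 20 (1.5 equiv), PhMe, 90 °C, sealed tube (water of condensation kept in the vessel, no base, no added Lewis acid); then H2O work-up
Reagents that add atoms: none
Why: Proposed new method: boronic acid 20 should condense with the 3'-OH and the ortho CH2OH of 12 to the six-membered 4H-1,3,2-benzodioxaborin 21 (ring closure by B–O condensation); re-addition of water at boron then gives a tetracoordinate borate in which O3' pushes and the boron-bound benzylic oxygen pulls, so that the benzylic C–O bond ionises to the boron-bound o-quinone methide 22, and the alkenyl group migrates from boron to the exocyclic CH2 through the six-membered B–O3'–C3'–C2'–CH2–C transition state with rearomatisation to aryl borate 23, which the work-up hydrolyses. The closest known reactions are the biphenol-catalysed addition of alkenylboronates to o-quinone methides made from o-hydroxybenzyl ethers, the Petasis borono-Mannich reaction of salicylaldehydes, and o-quinone methide generation from 2-aryl-4H-1,3,2-benzodioxaborins; what is new is a primary (CH2) o-quinone methide with the boron carried by the substrate's own phenol. No ring of the target is closed (the dioxaborin is temporary) and no stereocentre is made; the migrating sp2 carbon keeps its configuration, so the E geometry from step 10 is carried over. The step needs C- over O-alkenylation, reaction only at the benzylic carbon and no erosion at C2: delivery from O3'-bound boron secures the first two, the MOM group on O4' prevents a five-membered catechol boronate from which the alkenyl group cannot reach CH2, and the base-free medium gives no enolate and so no retro-oxa-Michael racemisation. The C4 ketone, the MOM acetals and the trisubstituted alkenes are inert to boronic acids.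

Step 13
Reactants: 24 (2S)-2-{2-[(2E)-3,7-dimethylocta-2,6-dien-1-yl]-3-hydroxy-4-(methoxymethoxy)phenyl}-7-(methoxymethoxy)chroman-4-one
Product: 25 (2S)-2-{2-[(2E)-3,7-dimethylocta-2,6-dien-1-yl]-3,4-dihydroxyphenyl}-7-hydroxychroman-4-one
Conditions: HCl (ca. 1 M), MeOH/THF, 23 → 40 °C
Reagents that add atoms: none
Why: Acid-catalysed transacetalisation of the aryl MOM ethers to methanol, under dilute acid that should neither racemise the flavanone nor protonate the trisubstituted alkenes next to the free 3'-OH.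

## Compound list

1 | 2,3-dihydroxybenzaldehyde | O=Cc1cccc(O)c1O | starting material
2 | 2-hydroxy-3-(methoxymethoxy)benzaldehyde | O=Cc1cccc(OCOC)c1O | intermediate
3 | 2-(hydroxymethyl)-6-(methoxymethoxy)phenol | OCc1cccc(OCOC)c1O | intermediate
4 | 2-(benzyloxy)-1-[(benzyloxy)methyl]-3-(methoxymethoxy)benzene | COCOc1cccc(COCc2ccccc2)c1OCc1ccccc1 | intermediate
5 | 1-bromo-3-(benzyloxy)-2-[(benzyloxy)methyl]-4-(methoxymethoxy)benzene | COCOc1ccc(Br)c(COCc2ccccc2)c1OCc1ccccc1 | intermediate
6 | {3-(benzyloxy)-2-[(benzyloxy)methyl]-4-(methoxymethoxy)phenyl}lithium | [Li]c1ccc(OCOC)c(OCc2ccccc2)c1COCc1ccccc1 | intermediate (not isolated)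
7 | lithium {3-(benzyloxy)-2-[(benzyloxy)methyl]-4-(methoxymethoxy)phenyl}triisopropoxyborate | CC(C)O[B-](OC(C)C)(OC(C)C)c1ccc(OCOC)c(OCc2ccccc2)c1COCc1ccccc1.[Li+] | intermediate (not isolated)
8 | {3-(benzyloxy)-2-[(benzyloxy)methyl]-4-(methoxymethoxy)phenyl}boronic acid | OB(O)c1ccc(OCOC)c(OCc2ccccc2)c1COCc1ccccc1 | intermediate
9 | 7-hydroxy-4H-chromen-4-one | O=c1ccoc2cc(O)ccc12 | starting material
10 | 7-(methoxymethoxy)-4H-chromen-4-one | COCOc1ccc2c(=O)ccoc2c1 | intermediate
11 | (2S)-2-{3-(benzyloxy)-2-[(benzyloxy)methyl]-4-(methoxymethoxy)phenyl}-7-(methoxymethoxy)chroman-4-one | C(OCc1ccccc1)c1c([C@@H]2CC(=O)c3ccc(OCOC)cc3O2)ccc(OCOC)c1OCc1ccccc1 | intermediate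
12 | (2S)-2-[3-hydroxy-2-(hydroxymethyl)-4-(methoxymethoxy)phenyl]-7-(methoxymethoxy)chroman-4-one | OCc1c([C@@H]2CC(=O)c3ccc(OCOC)cc3O2)ccc(OCOC)c1O | intermediate
13 | 6-methylhept-5-en-2-one | CC(=O)CCC=C(C)C | starting material
14 | diethyl 6-methylhepta-1,5-dien-2-yl phosphate | CC(C)=CCCC(=C)OP(=O)(OCC)OCC | intermediate (not isolated)
15 | 6-methylhept-5-en-1-yne | CC(C)=CCCC#C | intermediate
16 | [(1E)-2,6-dimethylhepta-1,5-dien-1-yl]dimethylalane | CC(C)=CCC/C(C)=C/[Al](C)C | intermediate (not isolated)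
17 | (1E)-1-iodo-2,6-dimethylhepta-1,5-diene | CC(C)=CCC/C(C)=C/I | intermediate
18 | [(1E)-2,6-dimethylhepta-1,5-dien-1-yl]lithium | CC(C)=CCC/C(C)=C/[Li] | intermediate (not isolated)
19 | lithium [(1E)-2,6-dimethylhepta-1,5-dien-1-yl]triisopropoxyborate | CC(C)=CCC/C(C)=C/[B-](OC(C)C)(OC(C)C)OC(C)C.[Li+] | intermediate (not isolated)
20 | [(1E)-2,6-dimethylhepta-1,5-dien-1-yl]boronic acid | CC(C)=CCC/C(C)=C/B(O)O | intermediate
21 | (2S)-2-{2-[(1E)-2,6-dimethylhepta-1,5-dien-1-yl]-8-(methoxymethoxy)-4H-1,3,2-benzodioxaborin-5-yl}-7-(methoxymethoxy)chroman-4-one | CC(C)=CCC/C(C)=C/B1OCc2c([C@@H]3CC(=O)c4ccc(OCOC)cc4O3)ccc(OCOC)c2O1 | intermediate (not isolated)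
22 | boron-bound o-quinone methide of ring B (zwitterionic dihydroxy(alkenyl)borate on O3', exocyclic CH2 on C2', 2S) | C=C1C(=[O+][B-](O)(O)/C=C(\C)CCC=C(C)C)C(OCOC)=CC=C1[C@@H]1CC(=O)c2ccc(OCOC)cc2O1 | intermediate (not isolated)
23 | dihydrogen borate ester of 24 at O3' | CC(C)=CCC/C(C)=C/Cc1c([C@@H]2CC(=O)c3ccc(OCOC)cc3O2)ccc(OCOC)c1OB(O)O | intermediate (not isolated)
24 | (2S)-2-{2-[(2E)-3,7-dimethylocta-2,6-dien-1-yl]-3-hydroxy-4-(methoxymethoxy)phenyl}-7-(methoxymethoxy)chroman-4-one | CC(C)=CCC/C(C)=C/Cc1c([C@@H]2CC(=O)c3ccc(OCOC)cc3O2)ccc(OCOC)c1O | intermediate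
25 | (2S)-2-{2-[(2E)-3,7-dimethylocta-2,6-dien-1-yl]-3,4-dihydroxyphenyl}-7-hydroxychroman-4-one | CC(C)=CCC/C(C)=C/Cc1c([C@@H]2CC(=O)c3ccc(O)cc3O2)ccc(O)c1O | target

## Step count and risks

Total steps: 13. Longest linear sequence: 9 (steps 1, 2, 3, 4, 5, 7, 8, 12, 13).

**Step 12 (proposed new method).** The benzylic C–O bond of the primary salicyl alcohol may not ionise at a temperature the alkenylboronic acid survives. Protodeboronation or oligomerisation of the o-quinone methide may then outrun the boron-to-carbon shift.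
Fallback, from 12 and back at 24, is the known anionic o-quinone methide alkylation run at the flavan-4-ol level, where base cannot open the pyranone:
- 12 is reduced (NaBH4, MeOH, 0 °C) to (2S)-2-[3-hydroxy-2-(hydroxymethyl)-4-(methoxymethoxy)phenyl]-7-(methoxymethoxy)chroman-4-ol F1, carried on as the C4 epimer mixture.
- The phenol alone is converted (Boc2O, i-Pr2NEt, cat. DMAP, CH2Cl2, −20 °C) into the aryl tert-butyl carbonate F2.
- Iodide 17 is turned, through alkenyllithium 18 (t-BuLi, then MgBr2·OEt2), into [(1E)-2,6-dimethylhepta-1,5-dien-1-yl]magnesium bromide F4.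
- F4 (4 equiv, THF, −78 → 0 °C) deprotonates both alcohols of F2; the Boc group moves to the benzylic alkoxide, tert-butyl carbonate leaves, and the Grignard reagent adds 1,4 to the o-quinone methide. This should give the geranylated flavan-4-ol F3.
- Activated MnO2 (CH2Cl2, 23 °C) oxidises the benzylic C4 alcohol and returns 24.

**Step 7.** Transmetalation and insertion of the hindered, ortho-substituted aryl group into the electron-rich chromone may be slow. Protodeboronation then consumes 8, or facial selectivity is poor.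
Fallback, from 5 and back at 11, is racemic ring construction followed by kinetic resolution:
- 5 is converted through aryllithium 6 (n-BuLi, THF, −78 °C; DMF) into 3-(benzyloxy)-2-[(benzyloxy)methyl]-4-(methoxymethoxy)benzaldehyde F5.
- 1-[2-Hydroxy-4-(methoxymethoxy)phenyl]ethan-1-one F6 is made from commercial 2',4'-dihydroxyacetophenone (MOMCl, K2CO3, acetone).
- Claisen–Schmidt condensation of F5 with F6 (KOH, EtOH, 23 °C) gives the 2'-hydroxychalcone F7.
- NaOAc in refluxing EtOH cyclises F7 to the racemic flavanone F8.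
- Asymmetric transfer hydrogenation (Rh or Ru TsDPEN catalyst, antipode chosen to reduce the 2R ketone, HCO2H/Et3N) should turn the 2R enantiomer into the cis-flavan-4-ol F9. Unreacted (S)-11 is separated by chromatography.

**Step 8.** Hydrogenolysis may go too far: the ArCH2–O bond may be cut to a methyl group, the dibenzylic ether may cleave on the wrong side, or the C4 ketone may be reduced.
Fallback, from 3 and back at 12, replaces reductive by fluoride deprotection:
- 3 is bis-silylated (TBSCl, imidazole, DMF) to tert-butyl{[2-(tert-butyldimethylsilyloxy)-3-(methoxymethoxy)phenyl]methoxy}dimethylsilane F10.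
- NBS in MeCN gives the bromide F11, para to OMOM.
- n-BuLi with B(OiPr)3 present (THF, −78 °C, which also suppresses retro-Brook silyl migration) leads through the aryllithium F12 and the lithium triisopropoxyborate F13 to the boronic acid F14.
- Rh-catalysed addition of F14 to 10 as in step 7 gives the bis-silylated (2S)-flavanone F15.
- Bu4NF/AcOH (THF, 0 °C) removes both silyl groups and returns 12.

## Further compounds

F1 | step 12 | (2S)-2-[3-hydroxy-2-(hydroxymethyl)-4-(methoxymethoxy)phenyl]-7-(methoxymethoxy)chroman-4-ol (C4 epimers) | OCc1c([C@@H]2CC(O)c3ccc(OCOC)cc3O2)ccc(OCOC)c1O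
F2 | step 12 | tert-butyl 2-(hydroxymethyl)-3-[(2S)-4-hydroxy-7-(methoxymethoxy)chroman-2-yl]-6-(methoxymethoxy)phenyl carbonate | OCc1c([C@@H]2CC(O)c3ccc(OCOC)cc3O2)ccc(OCOC)c1OC(=O)OC(C)(C)C
F3 | step 12 | (2S)-2-{2-[(2E)-3,7-dimethylocta-2,6-dien-1-yl]-3-hydroxy-4-(methoxymethoxy)phenyl}-7-(methoxymethoxy)chroman-4-ol (C4 epimers) | CC(C)=CCC/C(C)=C/Cc1c([C@@H]2CC(O)c3ccc(OCOC)cc3O2)ccc(OCOC)c1O
F4 | step 12 | [(1E)-2,6-dimethylhepta-1,5-dien-1-yl]magnesium bromide | CC(C)=CCC/C(C)=C/[Mg]Br
F5 | step 7 | 3-(benzyloxy)-2-[(benzyloxy)methyl]-4-(methoxymethoxy)benzaldehyde | O=Cc1ccc(OCOC)c(OCc2ccccc2)c1COCc1ccccc1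
F6 | step 7 | 1-[2-hydroxy-4-(methoxymethoxy)phenyl]ethan-1-one | CC(=O)c1ccc(OCOC)cc1O
F7 | step 7 | (2E)-3-{3-(benzyloxy)-2-[(benzyloxy)methyl]-4-(methoxymethoxy)phenyl}-1-[2-hydroxy-4-(methoxymethoxy)phenyl]prop-2-en-1-one | O=C(/C=C/c1ccc(OCOC)c(OCc2ccccc2)c1COCc1ccccc1)c1ccc(OCOC)cc1O
F8 | step 7 | racemic 2-{3-(benzyloxy)-2-[(benzyloxy)methyl]-4-(methoxymethoxy)phenyl}-7-(methoxymethoxy)chroman-4-one | C(OCc1ccccc1)c1c(C2CC(=O)c3ccc(OCOC)cc3O2)ccc(OCOC)c1OCc1ccccc1
F9 | step 7 | (2R,4R)-2-{3-(benzyloxy)-2-[(benzyloxy)methyl]-4-(methoxymethoxy)phenyl}-7-(methoxymethoxy)chroman-4-ol (2,4-cis) | C(OCc1ccccc1)c1c([C@H]2C[C@@H](O)c3ccc(OCOC)cc3O2)ccc(OCOC)c1OCc1ccccc1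
F10 | step 8 | tert-butyl{[2-(tert-butyldimethylsilyloxy)-3-(methoxymethoxy)phenyl]methoxy}dimethylsilane | COCOc1cccc(CO[Si](C)(C)C(C)(C)C)c1O[Si](C)(C)C(C)(C)C
F11 | step 8 | {[6-bromo-2-(tert-butyldimethylsilyloxy)-3-(methoxymethoxy)phenyl]methoxy}(tert-butyl)dimethylsilane | COCOc1ccc(Br)c(CO[Si](C)(C)C(C)(C)C)c1O[Si](C)(C)C(C)(C)C
F12 | step 8 | {3-(tert-butyldimethylsilyloxy)-2-[(tert-butyldimethylsilyloxy)methyl]-4-(methoxymethoxy)phenyl}lithium | [Li]c1ccc(OCOC)c(O[Si](C)(C)C(C)(C)C)c1CO[Si](C)(C)C(C)(C)C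
F13 | step 8 | lithium {3-(tert-butyldimethylsilyloxy)-2-[(tert-butyldimethylsilyloxy)methyl]-4-(methoxymethoxy)phenyl}triisopropoxyborate | CC(C)O[B-](OC(C)C)(OC(C)C)c1ccc(OCOC)c(O[Si](C)(C)C(C)(C)C)c1CO[Si](C)(C)C(C)(C)C.[Li+]
F14 | step 8 | {3-(tert-butyldimethylsilyloxy)-2-[(tert-butyldimethylsilyloxy)methyl]-4-(methoxymethoxy)phenyl}boronic acid | COCOc1ccc(B(O)O)c(CO[Si](C)(C)C(C)(C)C)c1O[Si](C)(C)C(C)(C)C
F15 | step 8 | (2S)-2-{3-(tert-butyldimethylsilyloxy)-2-[(tert-butyldimethylsilyloxy)methyl]-4-(methoxymethoxy)phenyl}-7-(methoxymethoxy)chroman-4-one | CC(C)(C)[Si](C)(C)OCc1c([C@@H]2CC(=O)c3ccc(OCOC)cc3O2)ccc(OCOC)c1O[Si](C)(C)C(C)(C)C
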